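**Plan**

- Numbering: ring O1–O2–C3–C4–C5–C6, side chain C1′–C10′ on C6. Retrosynthetic cuts, in order: acid ← methyl ester; C3–CH2CO2Me and C6–CH3 (each a nucleophile added to a peroxycarbenium ion); O1–C6 and O2–C3 (H2O2 bridge); C4–C5 (oxidative enamine/enol silane coupling).
- Enabling feature: C3 and C6, the two carbons on the peroxide oxygens of the 1,2-dioxane ring, stand 1,4 to each other across C4–C5, and each carries one carbon substituent that can arrive as a nucleophile. The ring is therefore the H2O2 ketal of a 2-methyl-4-oxo aldehyde (C3 = CHO, C6 = C=O).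
- Forward: the side chain is joined first (citronellyl bromide + phenethyl Grignard, ozonolysis, bromide, conjugate addition to pentenone) to a methyl ketone. Its enol silane is coupled with propanal and bridged with H2O2 in one flask, which closes the only ring. Then C6–CH3, C3–CH2CO2Me and hydrolysis follow.
- Stereochemistry: C6′ from (R)-citronellyl bromide; C2′ by copper/ferrocenyl-diphosphine conjugate addition; C4 by the imidazolidinone catalyst in the key step. C6 and C3 are set by axial attack on peroxycarbenium half-chairs held by the C4 methyl group, which converts the anomeric mixtures into single isomers.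

Key step: step 6

Remark: the sense of induction of the imidazolidinone (step 6) and of the ferrocenyl diphosphine (step 4) is assigned from the usual shielding models; the mirror-image catalyst or ligand would be used if a model reaction showed the opposite sense.

**Step 1**
Reactants: 1 (R)-citronellyl bromide; 2 2-phenylethylmagnesium chloride
Product: 3 (S)-(5,9-dimethyldec-8-en-1-yl)benzene
Conditions: Li2CuCl4 (3 mol%), THF, −10 °C to rt
Reagents that add atoms: none
Why: Copper-catalysed sp3–sp3 coupling of a primary alkyl bromide with a primary Grignard reagent (Kochi coupling) should leave the remote chiral-pool centre untouched; its descriptor changes from R to S only because the priorities change.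

**Step 2**
Reactants: 3 (S)-(5,9-dimethyldec-8-en-1-yl)benzene
Product: 4 (S)-4-methyl-8-phenyloctan-1-ol
Conditions: O3, CH2Cl2–MeOH, −78 °C; then NaBH4, −78 °C to rt
Reagents that add atoms: ozone, [O-][O+]=O
Why: Ozonolysis of the electron-rich trisubstituted alkene (the arene reacts far more slowly) with reductive work-up should give the primary alcohol directly.

**Step 3**
Reactants: 4 (S)-4-methyl-8-phenyloctan-1-ol
Product: 5 (S)-(8-bromo-5-methyloctyl)benzene
Conditions: CBr4, PPh3, CH2Cl2, 0 °C
Reagents that add atoms: carbon tetrabromide, BrC(Br)(Br)Br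
Why: Appel bromination of an unhindered primary alcohol.

**Step 4**
Reactants: 5 (S)-(8-bromo-5-methyloctyl)benzene; 6 (E)-pent-3-en-2-one
Product: 8 (4R,8S)-4,8-dimethyl-12-phenyldodecan-2-one, via Grignard reagent 7 (not isolated)
Conditions: Mg, Et2O, reflux; then added to 6, CuBr·SMe2 (5 mol%), (S)-1-[(R)-2-(diphenylphosphino)ferrocenyl]ethyldicyclohexylphosphine (6 mol%), tBuOMe, −75 °C
Reagents that add atoms: none
Why: Copper-catalysed asymmetric conjugate addition of a primary alkyl Grignard reagent to an acyclic E-enone should deliver the chain to one face of the methyl-bearing β-carbon, setting C2′ (4R in the ketone) under control of the chiral diphosphine–copper complex.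

**Step 5**
Reactants: 8 (4R,8S)-4,8-dimethyl-12-phenyldodecan-2-one
Product: 9 trimethyl{[(4R,8S)-4,8-dimethyl-12-phenyldodec-1-en-2-yl]oxy}silane
Conditions: LiN(iPr)2, THF, −78 °C; Me3SiCl, Et3N
Reagents that add atoms: chlorotrimethylsilane, C[Si](C)(C)Cl
Why: Kinetic deprotonation at the methyl group (the less hindered α-position) and O-silylation should give the terminal enol silane.

**Step 6**
Reactants: 9 trimethyl{[(4R,8S)-4,8-dimethyl-12-phenyldodec-1-en-2-yl]oxy}silane; 10 propanal (3 equiv)
Product: 12 (4S)-6-[(2R,6S)-2,6-dimethyl-10-phenyldecyl]-3,6-dimethoxy-4-methyl-1,2-dioxane as a mixture of C3 and C6 epimers, via keto aldehyde 11 (not isolated)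
Conditions: (2R,5R)-5-benzyl-2-tert-butyl-3-methylimidazolidin-4-one·CF3CO2H (20 mol%), (NH4)2Ce(NO3)6 (2.2 equiv), H2O (2 equiv), 2,6-di-tert-butylpyridine, DME, −20 °C; then MeOH, urea–H2O2 (6 equiv), camphorsulfonic acid (0.5 equiv), 0 °C
Reagents that add atoms: hydrogen peroxide (used as its urea adduct), OO; methanol, CO
Why: The imidazolidinone and 10 form an E-enamine that (NH4)2Ce(NO3)6 oxidises to a 3π-electron radical cation; this adds through C4 to the CH2 terminus (C5) of 9 on the face remote from the catalyst benzyl group, and oxidation and desilylation of the α-silyloxy radical give keto aldehyde 11 (closest known type: organo-SOMO α-enolation of aldehydes with enol silanes). In the second stage H2O2 adds to the aldehyde carbon C3 and the hydroperoxide closes on the C6 ketone (6-exo-trig hemiketalisation, O1–C6), and methanol caps both anomeric carbons under acid (closest known type: bridging of 1,4-dicarbonyl compounds with H2O2 to 1,2-dioxane-3,6-diols). The 1,2-dioxane ring is thus closed by ketalisation at the two carbonyl carbons. C4 is the only new centre that must be controlled and is set by the catalyst (4S); C3 and C6 arise as anomeric mixtures that steps 7 and 8 pass through planar peroxycarbenium ions. The step needs bridging through O–O to win over closure through a single oxygen or furan formation, which the excess of H2O2, its α-effect nucleophilicity and the low temperature should secure, and it needs C4 to survive, which the cold, weakly acidic second stage should allow.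

**Step 7**
Reactants: 12 (4S)-6-[(2R,6S)-2,6-dimethyl-10-phenyldecyl]-3,6-dimethoxy-4-methyl-1,2-dioxane
Product: 13 (4S,6R)-6-[(2R,6S)-2,6-dimethyl-10-phenyldecyl]-3-methoxy-4,6-dimethyl-1,2-dioxane as both C3 epimers
Conditions: Me3Al (3 equiv), Me3SiOSO2CF3 (0.2 equiv), CH2Cl2, −78 °C
Reagents that add atoms: trimethylaluminium, C[Al](C)C
Why: Proposed new method: the silyl triflate should ionise the more substituted ketal carbon C6 (the exocyclic methoxy group leaves) to a peroxycarbenium ion whose half-chair keeps the C4 methyl pseudo-equatorial, and Me3Al should deliver methyl along the axial trajectory, trans to the C4 methyl, from every C3/C6 epimer of 12 (stereoconvergent, 6R); the closest known reaction types are the Lewis-acid substitution of cyclic peroxyketals by allylsilanes and silyl enol ethers through peroxycarbenium ions and the methylation of peroxide-containing cyclic oxocarbenium ions with organoaluminium reagents.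

**Step 8**
Reactants: 13 (4S,6R)-6-[(2R,6S)-2,6-dimethyl-10-phenyldecyl]-3-methoxy-4,6-dimethyl-1,2-dioxane
Product: 14 methyl 2-[(3S,4S,6R)-6-[(2R,6S)-2,6-dimethyl-10-phenyldecyl]-4,6-dimethyl-1,2-dioxan-3-yl]acetate
Conditions: CH2=C(OMe)OSiMe2tBu (3 equiv), Me3SiOSO2CF3 (0.3 equiv), CH2Cl2, −78 °C
Reagents that add atoms: 1-(tert-butyldimethylsilyloxy)-1-methoxyethene, C=C(OC)O[Si](C)(C)C(C)(C)C
Why: Mukaiyama-type substitution of an alkoxy-1,2-dioxane through its peroxycarbenium ion (known for cyclic peroxyacetals and peroxyketals with silyl ketene acetals) should proceed by axial attack at C3 on the one half-chair that keeps the C4 methyl and the C6 chain pseudo-equatorial (the other would place them 1,3-diaxial), giving the 3,4-cis isomer with the acetate arm trans to the axial C6 methyl (3S) from both C3 epimers of 13.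

**Step 9**
Reactants: 14 methyl 2-[(3S,4S,6R)-6-[(2R,6S)-2,6-dimethyl-10-phenyldecyl]-4,6-dimethyl-1,2-dioxan-3-yl]acetate
Product: 15 2-[(3S,4S,6R)-6-[(2R,6S)-2,6-dimethyl-10-phenyldecyl]-4,6-dimethyl-1,2-dioxan-3-yl]acetic acid
Conditions: LiOH, THF–H2O, 0 °C; then 1 M HCl
Reagents that add atoms: lithium hydroxide, [Li+].[OH-]
Why: Saponification of a methyl ester, a transformation that dialkyl peroxides of the 1,2-dioxane-3-acetate type are known to tolerate at low temperature, should give the target without touching the stereocentres.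

**Compound list**

1 | (R)-citronellyl bromide, (R)-8-bromo-2,6-dimethyloct-2-ene | C[C@@H](CCBr)CCC=C(C)C | starting material
2 | 2-phenylethylmagnesium chloride | Cl[Mg]CCc1ccccc1 | starting material
3 | (S)-(5,9-dimethyldec-8-en-1-yl)benzene | C[C@@H](CCCCc1ccccc1)CCC=C(C)C | intermediate
4 | (S)-4-methyl-8-phenyloctan-1-ol | C[C@@H](CCCCc1ccccc1)CCCO | intermediate
5 | (S)-(8-bromo-5-methyloctyl)benzene | C[C@@H](CCCCc1ccccc1)CCCBr | intermediate
6 | (E)-pent-3-en-2-one | C/C=C/C(C)=O | starting material
7 | (S)-(4-methyl-8-phenyloctyl)magnesium bromide | C[C@@H](CCCCc1ccccc1)CCC[Mg]Br | intermediate (not isolated)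
8 | (4R,8S)-4,8-dimethyl-12-phenyldodecan-2-one | C[C@@H](CCCCc1ccccc1)CCC[C@@H](C)CC(C)=O | intermediate
9 | trimethyl{[(4R,8S)-4,8-dimethyl-12-phenyldodec-1-en-2-yl]oxy}silane | C[C@@H](CCCCc1ccccc1)CCC[C@@H](C)CC(=C)O[Si](C)(C)C | intermediate
10 | propanal | CCC=O | starting material
11 | (2S,6R,10S)-2,6,10-trimethyl-4-oxo-14-phenyltetradecanal | C[C@@H](CCCCc1ccccc1)CCC[C@@H](C)CC(=O)C[C@H](C)C=O | intermediate (not isolated)
12 | (4S)-6-[(2R,6S)-2,6-dimethyl-10-phenyldecyl]-3,6-dimethoxy-4-methyl-1,2-dioxane (C3 and C6 epimers) | C[C@@H](CCCCc1ccccc1)CCC[C@@H](C)CC1(OC)C[C@H](C)C(OC)OO1 | intermediate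
13 | (4S,6R)-6-[(2R,6S)-2,6-dimethyl-10-phenyldecyl]-3-methoxy-4,6-dimethyl-1,2-dioxane (C3 epimers) | C[C@@H](CCCCc1ccccc1)CCC[C@@H](C)C[C@]1(C)C[C@H](C)C(OC)OO1 | intermediate
14 | methyl 2-[(3S,4S,6R)-6-[(2R,6S)-2,6-dimethyl-10-phenyldecyl]-4,6-dimethyl-1,2-dioxan-3-yl]acetate | C[C@@H](CCCCc1ccccc1)CCC[C@@H](C)C[C@]1(C)C[C@H](C)[C@H](CC(=O)OC)OO1 | intermediate
15 | 2-[(3S,4S,6R)-6-[(2R,6S)-2,6-dimethyl-10-phenyldecyl]-4,6-dimethyl-1,2-dioxan-3-yl]acetic acid | C[C@@H](CCCCc1ccccc1)CCC[C@@H](C)C[C@]1(C)C[C@H](C)[C@H](CC(=O)O)OO1 | target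

**Totals**

Total step count: 9. Longest linear sequence: 9 steps (1 to 15).

**Steps most likely to fail**

Step 7. The organoaluminium reagent may reduce or cleave the O–O bond, the acetal carbon C3 may ionise together with C6, or the peroxycarbenium ion may open or lose a proton before methyl is transferred. The fallback uses known chemistry, sets out from keto aldehyde 11 (isolated after the first stage of step 6) and comes back at ester 14. An aldehyde-selective Wittig reaction with Ph3P=CHCO2Me should give methyl (2E,4S,8R,12S)-4,8,12-trimethyl-6-oxo-16-phenylhexadec-2-enoate F1. Methylenation of the ketone with Zn/CH2Br2/TiCl4 should give methyl (2E,4S,8R,12S)-4,8,12-trimethyl-6-methylidene-16-phenylhexadec-2-enoate F2. Isayama–Mukaiyama hydroperoxysilylation of its 1,1-disubstituted alkene (Co(acac)2, Et3SiH, O2) should give the tertiary silyl peroxide methyl (2E,4S,8R,12S)-4,6,8,12-tetramethyl-16-phenyl-6-(triethylsilylperoxy)hexadec-2-enoate F3 as both C6 epimers. Desilylation (HCl, MeOH) and intramolecular oxa-Michael addition (Et2NH, CF3CH2OH) should then give 14, to be separated from its C6 and C3 epimers by chromatography.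

Step 6. In the second stage the keto aldehyde may close through a single oxygen (2,5-dimethoxytetrahydrofuran) or dehydrate to a furan faster than it is bridged by O–O, and the acid may erode the C4 centre. The fallback sets out from 11 (isolated after the first stage) and comes back at 12. Aldehyde-selective acetalisation (HC(OMe)3, MeOH, CeCl3·7H2O) should give (2S,6R,10S)-1,1-dimethoxy-2,6,10-trimethyl-14-phenyltetradecan-4-one F4. Urea–H2O2 with Sc(OTf)3 in MeOH should then place a methoxy hydroperoxide on the ketone alone, giving (2S,6R,10S)-4-hydroperoxy-1,1,4-trimethoxy-2,6,10-trimethyl-14-phenyltetradecane F5, whose only free nucleophile is the OOH group. With camphorsulfonic acid this should close onto the acetal carbon by exchange to give 12.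

Step 8. Lewis-acid-induced heterolysis of the O–O bond of the secondary peroxyacetal (Hock-type fragmentation) or proton loss from the peroxycarbenium ion may outrun C–C bond formation. The fallback sets out from 13 and comes back at 14. Mild aqueous acid (AcOH, H2O, THF) should give (4S,6R)-6-[(2R,6S)-2,6-dimethyl-10-phenyldecyl]-4,6-dimethyl-1,2-dioxan-3-ol F6, which is in equilibrium with its open hydroperoxy aldehyde. Horner–Wadsworth–Emmons olefination with trimethyl phosphonoacetate (LiCl, iPr2NEt, MeCN) should give methyl (2E,4S,6R,8R,12S)-6-hydroperoxy-4,6,8,12-tetramethyl-16-phenylhexadec-2-enoate F7. Intramolecular oxa-Michael addition of the tertiary hydroperoxide (Et2NH, CF3CH2OH) should give 14, to be separated from its C3 epimer.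

**Further compounds**

F1 | step 7 | methyl (2E,4S,8R,12S)-4,8,12-trimethyl-6-oxo-16-phenylhexadec-2-enoate | C[C@@H](CCCCc1ccccc1)CCC[C@@H](C)CC(=O)C[C@H](C)/C=C/C(=O)OC
F2 | step 7 | methyl (2E,4S,8R,12S)-4,8,12-trimethyl-6-methylidene-16-phenylhexadec-2-enoate | C[C@@H](CCCCc1ccccc1)CCC[C@@H](C)CC(=C)C[C@H](C)/C=C/C(=O)OC
F3 | step 7 | methyl (2E,4S,8R,12S)-4,6,8,12-tetramethyl-16-phenyl-6-(triethylsilylperoxy)hexadec-2-enoate (C6 epimers) | C[C@@H](CCCCc1ccccc1)CCC[C@@H](C)CC(C)(OO[Si](CC)(CC)CC)C[C@H](C)/C=C/C(=O)OC
F4 | step 6 | (2S,6R,10S)-1,1-dimethoxy-2,6,10-trimethyl-14-phenyltetradecan-4-one | C[C@@H](CCCCc1ccccc1)CCC[C@@H](C)CC(=O)C[C@H](C)C(OC)OC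
F5 | step 6 | (2S,6R,10S)-4-hydroperoxy-1,1,4-trimethoxy-2,6,10-trimethyl-14-phenyltetradecane | C[C@@H](CCCCc1ccccc1)CCC[C@@H](C)CC(OC)(OO)C[C@H](C)C(OC)OC
F6 | step 8 | (4S,6R)-6-[(2R,6S)-2,6-dimethyl-10-phenyldecyl]-4,6-dimethyl-1,2-dioxan-3-ol | C[C@@H](CCCCc1ccccc1)CCC[C@@H](C)C[C@]1(C)C[C@H](C)C(O)OO1
F7 | step 8 | methyl (2E,4S,6R,8R,12S)-6-hydroperoxy-4,6,8,12-tetramethyl-16-phenylhexadec-2-enoate | C[C@@H](CCCCc1ccccc1)CCC[C@@H](C)C[C@](OO)(C)C[C@H](C)/C=C/C(=O)OC
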